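The benzene ring (ring A) of the tetralone is opened at C6–C7 and C4a–C5. Tetralone atoms C7, C8 with its oxygen, C8a and C4a are the diene of a 4-methoxy-2-pyrone fused to ring B, so that only C5 and C6 have to come from an alkyne. One thermal operation, [4+2] addition of a 3-phenylpropiolate ester followed by loss of CO2, closes ring A at the arene oxidation level with phenyl, carboxyl and the C8 oxygen in place. The precursor is (S)-7-silyloxy-4-methoxy-7,8-dihydro-2H-chromene-2,5(6H)-dione, which already holds ring B, its ketone and the carbinol centre. The carboxyl is later grown into the hydroxypyrone.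

Key step: step 8

Assumption: in step 5 the lipase is taken to hydrolyse the (S)-acetate faster than the (R)-acetate (the pyrone-fused side of ring B acting as the large substituent); the sense of this preference has to be confirmed in the first run.

Numbering: chromene numbering is used for 6–9, naphthalene numbering for 13–20, and tetralone numbering (C1 ketone, C3 carbinol, C8 phenol) where stated.

Step 1
Reactants: 1 phloroglucinol
Product: 2 5-hydroxycyclohexane-1,3-dione
Conditions: H2 (3 atm), 5% Rh/Al2O3, NaOH (1.0 equiv), H2O, rt; then HCl to pH 3, 0 °C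
Reagents that add atoms: none
Why: Partial catalytic hydrogenation of the monosodium phenolate, the same reaction type as the reduction of resorcinol to cyclohexane-1,3-dione, should stop after one equivalent of H2 because the product is present as the enolate of a vinylogous acid, and the hydroxy dione formed is achiral.

Step 2
Reactants: 2 5-hydroxycyclohexane-1,3-dione
Product: 4 3,5-dioxocyclohexyl acetate, via enol acetate 3 (not isolated)
Conditions: Ac2O (2.5 equiv), pyridine, 0 °C → rt; then H2O, rt; acidify to pH 3, extract
Reagents that add atoms: acetic anhydride CC(=O)OC(C)=O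
Why: Acetylation (nucleophilic acyl substitution) covers the secondary alcohol, while the enol acetate that forms alongside in 3 is a vinylogous anhydride and is hydrolysed selectively by water in the same pot, so that the alkyl acetate is left to shield the alcohol from malonyl dichloride and to serve as the handle for the enzymatic resolution.

Step 3
Reactants: 4 3,5-dioxocyclohexyl acetate; 5 malonyl dichloride
Product: 6 (±)-4-hydroxy-2,5-dioxo-5,6,7,8-tetrahydro-2H-chromen-7-yl acetate
Conditions: 5 (1.1 equiv), CH2Cl2, 0 °C → rt, N2 sweep, no base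
Reagents that add atoms: none
Why: Twofold acylation of the enolised dione by the bis-acid chloride, C-acylation at C2 and then lactonisation through the neighbouring enol oxygen (the malonyl dichloride annulation of 1,3-diones to 4-hydroxy-2-pyrones), closes the pyrone ring without base, which the acetate tolerates, and since either of the two equivalent enol oxygens can close the lactone the acetoxy carbon becomes stereogenic as a racemate.

Step 4
Reactants: 6 (±)-4-hydroxy-2,5-dioxo-5,6,7,8-tetrahydro-2H-chromen-7-yl acetate
Product: 7 (±)-4-methoxy-2,5-dioxo-5,6,7,8-tetrahydro-2H-chromen-7-yl acetate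
Conditions: MeOH (1.5 equiv), PPh3, DIAD, THF, 0 °C → rt
Reagents that add atoms: methanol CO
Why: Mitsunobu etherification of the acidic pyrone hydroxyl (a vinylogous carboxylic acid) with methanol should alkylate O4 under neutral conditions, so the carbonate base of a classical methylation, which could eliminate the beta-acetoxy ketone and aromatise ring B, is avoided.

Step 5
Reactants: 7 (±)-4-methoxy-2,5-dioxo-5,6,7,8-tetrahydro-2H-chromen-7-yl acetate
Product: 8 (S)-7-hydroxy-4-methoxy-7,8-dihydro-2H-chromene-2,5(6H)-dione
Conditions: immobilised Candida antarctica lipase B, 0.1 M phosphate buffer pH 7.0/MTBE, 30 °C, stopped before half conversion; chromatography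
Reagents that add atoms: none
Why: Lipase-catalysed enantioselective hydrolysis (kinetic resolution) of the secondary acetate is expected to deacylate the (S)-enantiomer and leave the (R)-acetate, which is removed by chromatography, so the configuration at C7 is selected and not created, and at pH 7 neither the methoxypyrone nor the beta-oxygenated ketone should be affected.

Step 6
Reactants: 8 (S)-7-hydroxy-4-methoxy-7,8-dihydro-2H-chromene-2,5(6H)-dione
Product: 9 (S)-7-(tert-butyldimethylsilyloxy)-4-methoxy-7,8-dihydro-2H-chromene-2,5(6H)-dione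
Conditions: TBSCl, imidazole, DMF, 0 °C → rt
Reagents that add atoms: tert-butyldimethylsilyl chloride CC(C)(C)[Si](C)(C)Cl
Why: Silylation of the secondary alcohol with the silyl chloride under imidazole catalysis (nucleophilic substitution at silicon) is a neutral reaction in which imidazole is too weak a base to start beta-elimination, and the stereocentre is not touched.

Step 7
Reactants: 10 3-phenylpropiolic acid
Product: 11 benzyl 3-phenylpropiolate
Conditions: BnBr, K2CO3, DMF, rt
Reagents that add atoms: benzyl bromide BrCc1ccccc1
Why: SN2 O-alkylation of the carboxylate at room temperature, where the arylpropiolate does not decarboxylate, installs a benzyl ester because the doubly ortho-substituted benzoate formed in step 8 can then be opened by hydrogenolysis at the O–CH2Ph bond, which is indifferent to crowding at the carbonyl and needs no base.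

Step 8
Reactants: 9 (S)-7-(tert-butyldimethylsilyloxy)-4-methoxy-7,8-dihydro-2H-chromene-2,5(6H)-dione; 11 benzyl 3-phenylpropiolate
Product: 13 benzyl (S)-7-(tert-butyldimethylsilyloxy)-4-methoxy-5-oxo-2-phenyl-5,6,7,8-tetrahydronaphthalene-1-carboxylate, via bicyclic lactone 12 (not isolated)
Conditions: 11 (4 equiv), o-dichlorobenzene (concentrated), BHT (cat.), sealed tube, Ar, 180 °C
Reagents that add atoms: none
Why: The s-cis diene C3=C4–C4a=C8a held in the pyrone ring of 9 undergoes a thermal, concerted but asynchronous [4+2] cycloaddition with ynoate 11 (pyrone C3 to the phenyl-bearing alkyne carbon, C8a to the ester-bearing carbon) to give the 2-oxabicyclo[2.2.2]octadienone 12, whose lactone bridge leaves as CO2 by retro-[4+2] cycloreversion as soon as it forms. The closest known reaction type is the Alder–Rickert-type benzannulation of 2-pyrones with acetylenic esters, a Diels–Alder/retro-Diels–Alder sequence. The one new ring, benzene ring A, is closed by intermolecular cycloaddition (two C–C bonds, C6–C7 and C4a–C5 in tetralone numbering) and becomes aromatic through the cycloreversion, so no oxidant is needed. No lasting stereocentre is made: the two bridgehead centres of 12 vanish on aromatisation, both diastereomers of 12 give the same arene, and the (S)-carbinol carbon is a spectator because no acid or base is present. The selectivity required is regiochemical, phenyl at C6 and ester at C5, and it should follow from the polarisation of the diene, whose C3 is the nucleophilic end (enol-ether beta-carbon of the 4-methoxy group, alpha to the lactone carbonyl) while C8a carries the ring oxygen and is the beta-carbon of the ring-B enone, matched with the electrophilic phenyl-bearing beta-carbon of the ynoate. An excess of 11 in a concentrated, neutral medium is used so that the bimolecular addition outruns thermal loss of silanol from the beta-silyloxy ketone.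

Step 9
Reactants: 13 benzyl (S)-7-(tert-butyldimethylsilyloxy)-4-methoxy-5-oxo-2-phenyl-5,6,7,8-tetrahydronaphthalene-1-carboxylate
Product: 14 (S)-7-(tert-butyldimethylsilyloxy)-4-methoxy-5-oxo-2-phenyl-5,6,7,8-tetrahydronaphthalene-1-carboxylic acid
Conditions: H2 (1 atm), 10% Pd/C, EtOAc, rt
Reagents that add atoms: none
Why: Catalytic hydrogenolysis of the benzyl ester cleaves the benzylic C–O bond under neutral conditions, so the hindered carbonyl need not be attacked and the aryl ketone, silyl ether, methyl ether and stereocentre should be untouched in a short reaction at 1 atm.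

Step 10
Reactants: 14 (S)-7-(tert-butyldimethylsilyloxy)-4-methoxy-5-oxo-2-phenyl-5,6,7,8-tetrahydronaphthalene-1-carboxylic acid; 15 2,2,6-trimethyl-4H-1,3-dioxin-4-one
Product: 17 6-{2-[(7S)-7-(tert-butyldimethylsilyloxy)-4-methoxy-5-oxo-2-phenyl-5,6,7,8-tetrahydronaphthalen-1-yl]-2-oxoethyl}-2,2-dimethyl-4H-1,3-dioxin-4-one, via acid chloride 16 (not isolated)
Conditions: 1-chloro-N,N,2-trimethylprop-1-en-1-amine, CH2Cl2, 0 °C → rt; the solution of 16 is added to 15 (2.5 equiv)/LiN(SiMe3)2 (2.5 equiv), THF, −78 °C; AcOH, −78 °C
Reagents that add atoms: 1-chloro-N,N,2-trimethylprop-1-en-1-amine CC(C)=C(Cl)N(C)C (supplies the chlorine of 16 only)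
Why: The alpha-chloroenamine converts the acid into acid chloride 16 without releasing HCl, and 16 then acylates the gamma-carbon of the lithium dienolate of 15 (a vinylogous Claisen-type C-acylation) at −78 °C, the second equivalent of dienolate taking up the acidic proton of the new 1,3-dicarbonyl unit, while the low temperature, the addition of 16 to the dienolate and the cold acidic quench should keep enolisation of the tetralone and beta-elimination of silanolate from competing.

Step 11
Reactants: 17 6-{2-[(7S)-7-(tert-butyldimethylsilyloxy)-4-methoxy-5-oxo-2-phenyl-5,6,7,8-tetrahydronaphthalen-1-yl]-2-oxoethyl}-2,2-dimethyl-4H-1,3-dioxin-4-one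
Product: 19 6-[(7S)-7-(tert-butyldimethylsilyloxy)-4-methoxy-5-oxo-2-phenyl-5,6,7,8-tetrahydronaphthalen-1-yl]-4-hydroxy-2H-pyran-2-one, via acylketene 18 (not isolated)
Conditions: toluene, 110 °C
Reagents that add atoms: none
Why: Thermal retro-[4+2] fragmentation of the dioxinone releases acetone and the acylketene 18, which is captured intramolecularly by the enol oxygen of the adjacent aryl ketone (acylketene lactonisation) to give the 4-hydroxy-2-pyrone under neutral conditions that leave the beta-silyloxy ketone alone.

Step 12
Reactants: 19 6-[(7S)-7-(tert-butyldimethylsilyloxy)-4-methoxy-5-oxo-2-phenyl-5,6,7,8-tetrahydronaphthalen-1-yl]-4-hydroxy-2H-pyran-2-one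
Product: 20 6-[(7S)-7-(tert-butyldimethylsilyloxy)-4-hydroxy-5-oxo-2-phenyl-5,6,7,8-tetrahydronaphthalen-1-yl]-4-hydroxy-2H-pyran-2-one
Conditions: BCl3 (4 equiv), CH2Cl2, −78 → −20 °C; then sat. aq NaHCO3
Reagents that add atoms: none
Why: Chelation-assisted Lewis-acid cleavage of an aryl methyl ether: boron bridges the C1 carbonyl (tetralone numbering) and the peri C8 methoxy oxygen and chloride removes the methyl group by SN2, a process fast at low temperature only for a methoxy group next to a carbonyl, so the silyl ether and the beta-silyloxy ketone should survive, the extra BCl3 being taken up reversibly by the acidic pyrone hydroxyl.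

Step 13
Reactants: 20 6-[(7S)-7-(tert-butyldimethylsilyloxy)-4-hydroxy-5-oxo-2-phenyl-5,6,7,8-tetrahydronaphthalen-1-yl]-4-hydroxy-2H-pyran-2-one
Product: 21 Wailupemycin F, 4-hydroxy-6-[(7S)-4,7-dihydroxy-5-oxo-2-phenyl-5,6,7,8-tetrahydronaphthalen-1-yl]-2H-pyran-2-one
Conditions: HF·pyridine, pyridine, THF, 0 °C → rt
Reagents that add atoms: none
Why: Fluoride-mediated cleavage of the Si–O bond (desilylation) in a pyridine-buffered, weakly acidic medium is chosen over basic fluoride sources so that the 3-hydroxy-1-tetralone is not dehydrated to a naphthol, and the carbinol carbon keeps its (S) configuration.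

Compound list

1 | phloroglucinol (benzene-1,3,5-triol) | Oc1cc(O)cc(O)c1 | starting material
2 | 5-hydroxycyclohexane-1,3-dione (achiral) | O=C1CC(O)CC(=O)C1 | intermediate
3 | 5-acetoxy-3-oxocyclohex-1-en-1-yl acetate (racemic enol acetate, not isolated) | CC(=O)OC1=CC(=O)CC(OC(C)=O)C1 | intermediate
4 | 3,5-dioxocyclohexyl acetate (achiral) | CC(=O)OC1CC(=O)CC(=O)C1 | intermediate
5 | malonyl dichloride | O=C(Cl)CC(=O)Cl | starting material
6 | (±)-4-hydroxy-2,5-dioxo-5,6,7,8-tetrahydro-2H-chromen-7-yl acetate | CC(=O)OC1CC(=O)c2c(O)cc(=O)oc2C1 | intermediate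
7 | (±)-4-methoxy-2,5-dioxo-5,6,7,8-tetrahydro-2H-chromen-7-yl acetate | COc1cc(=O)oc2c1C(=O)CC(OC(C)=O)C2 | intermediate
8 | (S)-7-hydroxy-4-methoxy-7,8-dihydro-2H-chromene-2,5(6H)-dione | COc1cc(=O)oc2c1C(=O)C[C@@H](O)C2 | intermediate
9 | (S)-7-(tert-butyldimethylsilyloxy)-4-methoxy-7,8-dihydro-2H-chromene-2,5(6H)-dione | COc1cc(=O)oc2c1C(=O)C[C@@H](O[Si](C)(C)C(C)(C)C)C2 | intermediate
10 | 3-phenylpropiolic acid (3-phenylprop-2-ynoic acid) | OC(=O)C#Cc1ccccc1 | starting material
11 | benzyl 3-phenylpropiolate | O=C(OCc1ccccc1)C#Cc1ccccc1 | intermediate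
12 | 2-oxabicyclo[2.2.2]octa-5,7-dien-3-one cycloadduct of 9 and 11 (lactone bridge between pyrone C3 and C8a, (S)-silyloxy carbon unchanged, both bridgehead diastereomers, not isolated) | O=C1OC23C[C@H](O[Si](C)(C)C(C)(C)C)CC(=O)C2=C(OC)C1C(c1ccccc1)=C3C(=O)OCc1ccccc1 | intermediate
13 | benzyl (S)-7-(tert-butyldimethylsilyloxy)-4-methoxy-5-oxo-2-phenyl-5,6,7,8-tetrahydronaphthalene-1-carboxylate | O=C(OCc1ccccc1)c1c(-c2ccccc2)cc(OC)c2c1C[C@H](O[Si](C)(C)C(C)(C)C)CC2=O | intermediate
14 | (S)-7-(tert-butyldimethylsilyloxy)-4-methoxy-5-oxo-2-phenyl-5,6,7,8-tetrahydronaphthalene-1-carboxylic acid | OC(=O)c1c(-c2ccccc2)cc(OC)c2c1C[C@H](O[Si](C)(C)C(C)(C)C)CC2=O | intermediate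
15 | 2,2,6-trimethyl-4H-1,3-dioxin-4-one | CC1=CC(=O)OC(C)(C)O1 | starting material
16 | (S)-7-(tert-butyldimethylsilyloxy)-4-methoxy-5-oxo-2-phenyl-5,6,7,8-tetrahydronaphthalene-1-carbonyl chloride (not isolated) | O=C(Cl)c1c(-c2ccccc2)cc(OC)c2c1C[C@H](O[Si](C)(C)C(C)(C)C)CC2=O | intermediate
17 | 6-{2-[(7S)-7-(tert-butyldimethylsilyloxy)-4-methoxy-5-oxo-2-phenyl-5,6,7,8-tetrahydronaphthalen-1-yl]-2-oxoethyl}-2,2-dimethyl-4H-1,3-dioxin-4-one | CC1(C)OC(CC(=O)c2c(-c3ccccc3)cc(OC)c3c2C[C@H](O[Si](C)(C)C(C)(C)C)CC3=O)=CC(=O)O1 | intermediate
18 | 5-[(7S)-7-(tert-butyldimethylsilyloxy)-4-methoxy-5-oxo-2-phenyl-5,6,7,8-tetrahydronaphthalen-1-yl]pent-1-ene-1,3,5-trione (acylketene, not isolated) | O=C=CC(=O)CC(=O)c1c(-c2ccccc2)cc(OC)c2c1C[C@H](O[Si](C)(C)C(C)(C)C)CC2=O | intermediate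
19 | 6-[(7S)-7-(tert-butyldimethylsilyloxy)-4-methoxy-5-oxo-2-phenyl-5,6,7,8-tetrahydronaphthalen-1-yl]-4-hydroxy-2H-pyran-2-one | O=c1cc(O)cc(-c2c(-c3ccccc3)cc(OC)c3c2C[C@H](O[Si](C)(C)C(C)(C)C)CC3=O)o1 | intermediate
20 | 6-[(7S)-7-(tert-butyldimethylsilyloxy)-4-hydroxy-5-oxo-2-phenyl-5,6,7,8-tetrahydronaphthalen-1-yl]-4-hydroxy-2H-pyran-2-one | O=c1cc(O)cc(-c2c(-c3ccccc3)cc(O)c3c2C[C@H](O[Si](C)(C)C(C)(C)C)CC3=O)o1 | intermediate
21 | Wailupemycin F, 4-hydroxy-6-[(7S)-4,7-dihydroxy-5-oxo-2-phenyl-5,6,7,8-tetrahydronaphthalen-1-yl]-2H-pyran-2-one | O=C1C[C@@H](O)Cc2c1c(O)cc(-c1ccccc1)c2-c1cc(O)cc(=O)o1 | target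

Total step count: 13. Longest linear sequence: 12 (steps 1–6 and 8–13 from phloroglucinol; step 7 is a one-step side branch).

Steps most likely to fail

Step 8. The cycloaddition may be too slow, because the ring-B carbonyl lowers the energy of the diene and its C8a terminus is fully substituted. Thermal loss of silanol from the beta-silyloxy ketone, which aromatises ring B, or polymerisation of the ynoate could then win, and a high temperature could also erode the regiocontrol. Fallback: setting out from 9, the ynoate is replaced by the more electrophilic, commercially available 3-phenylprop-2-ynal, which should add at a lower temperature (toluene, about 120 °C) with the same bond pairing. Loss of CO2 from the bridged lactone F1 (not isolated) gives (S)-7-(tert-butyldimethylsilyloxy)-4-methoxy-5-oxo-2-phenyl-5,6,7,8-tetrahydronaphthalene-1-carbaldehyde F2. Pinnick oxidation of this hindered aldehyde (NaClO2, NaH2PO4, 2-methylbut-2-ene, t-BuOH/H2O) returns to the route at acid 14, so that steps 7 and 9 are not needed.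

Step 5. The enzyme may discriminate poorly between the enantiomers, because the carbinol carbon is flanked by two CH2 groups and the two sides of ring B differ only two atoms further out; the alcohol would then be formed with insufficient enantiomeric purity. Fallback: setting out from 7, the acetate of both enantiomers is hydrolysed at pH 7 with an unselective esterase (pig liver esterase) to racemic 7-hydroxy-4-methoxy-7,8-dihydro-2H-chromene-2,5(6H)-dione F3, which is silylated as in step 6 to racemic 7-(tert-butyldimethylsilyloxy)-4-methoxy-7,8-dihydro-2H-chromene-2,5(6H)-dione F4. The enantiomers of F4 are separated by preparative chromatography on a chiral stationary phase (amylose tris(3,5-dimethylphenylcarbamate), supercritical CO2/MeOH), the configuration being assigned by vibrational circular dichroism. The (S)-enantiomer is 9, where the route is rejoined before step 8.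

Step 10. Proton transfer from the CH2 group next to the tetralone carbonyl to the basic dienolate may be followed by loss of silanolate and aromatisation of ring B, and slow attack on the doubly ortho-substituted aroyl chloride may let O-acylation or self-condensation compete. Fallback: setting out from 14 (converted into 16 as before), the basic dienolate is replaced by a neutral carbon nucleophile. 1-Methoxy-1,3-bis(trimethylsilyloxy)buta-1,3-diene, the bis(silyl enol ether) of methyl acetoacetate, is acylated at its terminal carbon by 16 in CH2Cl2 from −78 °C to room temperature without base or Lewis acid. This gives the silyl ketene acetal F5 (not isolated), which aqueous work-up hydrolyses to methyl 5-[(7S)-7-(tert-butyldimethylsilyloxy)-4-methoxy-5-oxo-2-phenyl-5,6,7,8-tetrahydronaphthalen-1-yl]-3,5-dioxopentanoate F6. Lactonisation of F6 with one equivalent of DBU in toluene at room temperature, with loss of methanol, gives 19, where the route is rejoined, so that step 11 is not needed.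

Further compounds

F1 | step 8 | 2-oxabicyclo[2.2.2]octa-5,7-dien-3-one cycloadduct of 9 and 3-phenylprop-2-ynal (both bridgehead diastereomers, not isolated) | O=C1OC23C[C@H](O[Si](C)(C)C(C)(C)C)CC(=O)C2=C(OC)C1C(c1ccccc1)=C3C=O
F2 | step 8 | (S)-7-(tert-butyldimethylsilyloxy)-4-methoxy-5-oxo-2-phenyl-5,6,7,8-tetrahydronaphthalene-1-carbaldehyde | O=Cc1c(-c2ccccc2)cc(OC)c2c1C[C@H](O[Si](C)(C)C(C)(C)C)CC2=O
F3 | step 5 | (±)-7-hydroxy-4-methoxy-7,8-dihydro-2H-chromene-2,5(6H)-dione | COc1cc(=O)oc2c1C(=O)CC(O)C2
F4 | step 5 | (±)-7-(tert-butyldimethylsilyloxy)-4-methoxy-7,8-dihydro-2H-chromene-2,5(6H)-dione | COc1cc(=O)oc2c1C(=O)CC(O[Si](C)(C)C(C)(C)C)C2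
F5 | step 10 | 5-[(7S)-7-(tert-butyldimethylsilyloxy)-4-methoxy-5-oxo-2-phenyl-5,6,7,8-tetrahydronaphthalen-1-yl]-1-methoxy-1-(trimethylsilyloxy)pent-1-ene-3,5-dione (silyl ketene acetal, not isolated) | COC(O[Si](C)(C)C)=CC(=O)CC(=O)c1c(-c2ccccc2)cc(OC)c2c1C[C@H](O[Si](C)(C)C(C)(C)C)CC2=O
F6 | step 10 | methyl 5-[(7S)-7-(tert-butyldimethylsilyloxy)-4-methoxy-5-oxo-2-phenyl-5,6,7,8-tetrahydronaphthalen-1-yl]-3,5-dioxopentanoate | COC(=O)CC(=O)CC(=O)c1c(-c2ccccc2)cc(OC)c2c1C[C@H](O[Si](C)(C)C(C)(C)C)CC2=O
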